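All runs stem from a simulated flask from invented constants.

1.76 is the number I read first. I call it the activation exponent n: the power of time at which the loss, minus the logarithm of the fraction of starting material left, grows between 2.00 min and 4.00 min, both runs taken together.

all flasks: precatalyst 18 mM
- south-east: starting material 0.70 M; reagent 1 M; run made earlier
- south: starting material 1.1 M; reagent 1 M; run made earlier
- flask: starting material 0.50 M; reagent 1.00 M

| run | time / min | product / % | starting material / % |
|---|---|---|---|
| south-east | 0.250 | 0 | 99.6 |
| south-east | 0.500 | 0.1 | 99.6 |
| south-east | 1.00 | 1.6 | 95.9 |
| south-east | 2.00 | 9.7 | 87.2 |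
| south-east | 4.00 | 34.8 | 62.2 |
| south | 0.250 | 0 | 99.0 |
| south | 0.500 | 0.6 | 99.1 |
| south | 1.00 | 1.9 | 96.2 |
| south | 2.00 | 10.1 | 86.8 |
| south | 4.00 | 33.6 | 62.4 |

(each reading ± 0.3 percentage points)

- factor on the rate of making product when 20 % of the starting material are converted if precatalyst is charged twice over
- factor on the rate when 20 % of the starting material are converted if precatalyst is charged at 4.0 mM instead

- no earlier run changes the charge of precatalyst; that part of a forecast is a guess

At 0.500 min the south-east run shows 0.1 % product, an induction period. In the middle, at 4.00 min, the south-east run keeps 62.2 % of its starting material and the south run 62.4 %. So within the scatter the two charges of starting material have lost the same fraction by then, and I carry that over to this flask of 0.50 M starting material. In the south-east run the readings then leave 3.00 % as neither starting material nor product.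

I take the speeding-up as catalyst growing out of precatalyst, at each moment a fixed share of the precatalyst charge. That is my guess, since no run varies the charge of precatalyst. Then, with charge meaning that of precatalyst:

loss ∝ charge × t^n

at equal conversion, charge × t^n stays the same

rate ∝ loss / t, so the factor on the rate is the n-th root of the charge ratio

Doubling gives 1.48, and 4.0 mM gives 0.426. The second is the weaker figure. The 20 % mark moves from 2.64 min to 6.18 min, later than the last reading at 4.00 min, so n is stretched there.

The forecast says 1.5 and 0.42, on the ground of “slow precatalyst activation that is far from finished”; its figures differ slightly from mine.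

The simulation gives 1.51 and 0.364.

    starting material + catalyst ⇌ catalyst + intermediate (K = 0.916, k = 0.304 L mol⁻¹ s⁻¹)
    precatalyst → catalyst (k = 0.00434 s⁻¹)
    reagent + catalyst + intermediate → catalyst + product (k = 7.76 L² mol⁻² s⁻¹)

In this flask catalyst stands at 54.2 % of its charge after 3.00 min and at 79.0 % after 6.00 min, a factor of 1.46 over a doubling of the time. Taken backward through the n-th root, the doubled charge corresponds to an exponent of 1.69, and the charge of 4.0 mM to 1.49, a lower one.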